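**Retrosynthetic overview**

- The 1,3-diketone is cut at its CH2–C(=O) bond on the ring B side (crossed Claisen condensation). This gives a ring A methyl ketone and a 4-oxygenated methyl benzoate for ring B, which is bought.
- The strategy rests on the substitution of ring A: acyl at C1, OMe at C2, prenyl at C3, free OH at C4, hydrogens at C5 and C6. This is a resorcinol with its methyl ether ortho and its free hydroxyl para to the ketone, and the prenyl group between the two oxygens.
- Ring A is therefore built, not substituted: a 2-prenyl-1,1-dimethoxy-3-silyloxybutadiene and but-3-yn-2-one form C1–C2 and C5–C6, and loss of methanol and of the silyl group gives the arene. It is the only ring formed in the route.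
- The diene comes from homoprenyl bromide and tetramethoxymethane: ortho ester, dealcoholation to the ketene acetal, C-acetylation, enol silylation.
- End game: MOM protection, Claisen condensation, removal of both MOM groups.

Key step: step 5

Remark: the target is drawn as the diketo tautomer. It will exist largely as the chelated enol, which is the same compound, and it has no stereocentre.

**Step 1**
Reactants: 1 5-bromo-2-methylpent-2-ene (homoprenyl bromide); 2 tetramethoxymethane (tetramethyl orthocarbonate)
Product: 4 6,6,6-trimethoxy-2-methylhex-2-ene (trimethyl ortho-5-methylhex-4-enoate), via homoprenylmagnesium bromide 3 (not isolated)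
Conditions: Mg, THF, reflux; then C(OMe)4, THF/PhMe, 80 °C; cold NaHCO3 (aq) work-up, distillation
Reagents that add atoms: none
Why: Grignard formation followed by the Tschitschibabin ortho ester synthesis, in which the alkylmagnesium bromide replaces one methoxide of the orthocarbonate; the ortho ester formed ionises less readily than the orthocarbonate, so addition should stop after one alkyl group, and no acid touches the trisubstituted alkene.

**Step 2**
Reactants: 4 6,6,6-trimethoxy-2-methylhex-2-ene
Product: 5 1,1-dimethoxy-5-methylhexa-1,4-diene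
Conditions: Al(OtBu)3 (5 mol %), neat, 180–200 °C, MeOH distilled off; then distillation at reduced pressure
Reagents that add atoms: none
Why: Aluminium-alkoxide-promoted dealcoholation of an ortho ester, the classical ketene acetal synthesis; the alkoxide assists ionisation to the dimethoxycarbenium ion and loss of the α-proton, removal of methanol drives the equilibrium, and the isolated alkene is inert under these non-acidic conditions.

**Step 3**
Reactants: 5 1,1-dimethoxy-5-methylhexa-1,4-diene; 6 acetyl chloride
Product: 7 3-(dimethoxymethylidene)-6-methylhept-5-en-2-one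
Conditions: AcCl, Et3N, Et2O, 0 °C to rt; filtration, used without chromatography
Reagents that add atoms: none
Why: C-acylation of a ketene O,O-acetal by an acid chloride; the electron-rich β-carbon attacks the acyl chloride and triethylamine removes the proton between the carbonyl and the dimethoxycarbenium carbon, which should give the push–pull acylketene acetal.

**Step 4**
Reactants: 7 3-(dimethoxymethylidene)-6-methylhept-5-en-2-one
Product: 8 [1,1-dimethoxy-2-(3-methylbut-2-enyl)buta-1,3-dien-3-yl]oxy-trimethylsilane
Conditions: LiN(i-Pr)2 (LDA), THF, −78 °C; then Me3SiCl, −78 °C to rt; non-aqueous work-up, used crude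
Reagents that add atoms: chlorotrimethylsilane, C[Si](C)(C)Cl
Why: Kinetic enolisation and O-silylation; the acetyl CH3 carries the only protons α to the carbonyl, so the cross-conjugated lithium enolate should form and be trapped on oxygen to give the 1,1-dimethoxy-3-silyloxy diene.

**Step 5**
Reactants: 8 [1,1-dimethoxy-2-(3-methylbut-2-enyl)buta-1,3-dien-3-yl]oxy-trimethylsilane; 9 but-3-yn-2-one
Product: 12 1-[4-hydroxy-2-methoxy-3-(3-methylbut-2-enyl)phenyl]ethanone, via cyclohexadiene ketal adduct 10 (not isolated), via aryl trimethylsilyl ether 11 (not isolated)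
Conditions: PhMe, 0 °C to 80 °C (sealed), until loss of MeOH is complete; then 0.5 M HCl (aq), THF, 0 °C
Reagents that add atoms: none
Why: This is a Diels–Alder benzannulation of a 1,1-dialkoxy-3-silyloxybutadiene with an alkynone, a reaction type established for the unsubstituted diene with propiolates and ynones. The silyl enol ether CH2 terminus, the most nucleophilic carbon of the diene, bonds to the ynone β-carbon and the ketene acetal carbon bonds to the α-carbon, either in an asynchronous concerted [4+2] addition or by Mukaiyama–Michael addition followed by six-membered ring closure of the allenolate onto the dimethoxycarbenium ion, so ring A is closed in a (4+2) mode by the two bonds that become C5–C6 and C1–C2. The cyclohexa-1,4-diene ketal 10 should then lose methanol by 1,4-elimination to give the aryl silyl ether 11, whose Si–O bond dilute acid cleaves, and aromatisation makes the sequence irreversible. No stereocentre is formed. The step needs regioselectivity (OMe ortho and OH para to the acetyl group) and chemoselectivity; the first follows from the matched polarisation of diene and ynone, the second from the inertness of the isolated trisubstituted prenyl alkene as a dienophile and from thermal conditions without Lewis acid, which leave the ynone carbonyl alone. The prenyl group on the central diene carbon favours the s-cis conformer and arrives at C3 between the two differentiated oxygens without any aromatic substitution.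

**Step 6**
Reactants: 12 1-[4-hydroxy-2-methoxy-3-(3-methylbut-2-enyl)phenyl]ethanone
Product: 13 1-[2-methoxy-4-(methoxymethoxy)-3-(3-methylbut-2-enyl)phenyl]ethanone
Conditions: MOMCl, i-Pr2NEt, CH2Cl2, 0 °C to rt
Reagents that add atoms: chloromethyl methyl ether, COCCl
Why: O-alkylation of the phenol (MOM protection) masks the acidic OH, so that only the methyl ketone is deprotonated in the Claisen step.

**Step 7**
Reactants: 14 methyl 4-hydroxybenzoate
Product: 15 methyl 4-(methoxymethoxy)benzoate
Conditions: MOMCl, i-Pr2NEt, CH2Cl2, 0 °C to rt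
Reagents that add atoms: chloromethyl methyl ether, COCCl
Why: O-alkylation of the phenol (MOM protection) keeps a phenoxide from deactivating the ester towards the enolate.

**Step 8**
Reactants: 13 1-[2-methoxy-4-(methoxymethoxy)-3-(3-methylbut-2-enyl)phenyl]ethanone; 15 methyl 4-(methoxymethoxy)benzoate
Product: 16 1-[2-methoxy-4-(methoxymethoxy)-3-(3-methylbut-2-enyl)phenyl]-3-[4-(methoxymethoxy)phenyl]propane-1,3-dione
Conditions: NaH (3 equiv.), THF, 0 °C to reflux; then AcOH, 0 °C
Reagents that add atoms: none
Why: Crossed Claisen condensation; the sodium enolate of the methyl ketone acylates on the non-enolisable aryl ester, deprotonation of the 1,3-diketone by further base drives the equilibrium, and the MOM ethers, the methyl ether and the prenyl group are inert to NaH.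

**Step 9**
Reactants: 16 1-[2-methoxy-4-(methoxymethoxy)-3-(3-methylbut-2-enyl)phenyl]-3-[4-(methoxymethoxy)phenyl]propane-1,3-dione
Product: 17 1-[4-hydroxy-2-methoxy-3-(3-methylbut-2-enyl)phenyl]-3-(4-hydroxyphenyl)propane-1,3-dione (target)
Conditions: HCl (1 M in MeOH), rt, short reaction time
Reagents that add atoms: none
Why: Acid-catalysed acetal exchange (methanolysis of the two MOM ethers) should free both phenols; the 2-methoxy group cannot cyclise onto the diketone, and mild, brief acid should spare the o-prenylphenol.

**Compound list**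

1 | 5-bromo-2-methylpent-2-ene | CC(C)=CCCBr | starting material
2 | tetramethoxymethane | COC(OC)(OC)OC | starting material
3 | (4-methylpent-3-enyl)magnesium bromide | CC(C)=CCC[Mg]Br | intermediate
4 | 6,6,6-trimethoxy-2-methylhex-2-ene | COC(OC)(OC)CCC=C(C)C | intermediate
5 | 1,1-dimethoxy-5-methylhexa-1,4-diene | COC(OC)=CCC=C(C)C | intermediate
6 | acetyl chloride | CC(=O)Cl | starting material
7 | 3-(dimethoxymethylidene)-6-methylhept-5-en-2-one | CC(=O)C(CC=C(C)C)=C(OC)OC | intermediate
8 | [1,1-dimethoxy-2-(3-methylbut-2-enyl)buta-1,3-dien-3-yl]oxy-trimethylsilane | COC(OC)=C(CC=C(C)C)C(=C)O[Si](C)(C)C | intermediate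
9 | but-3-yn-2-one | CC(=O)C#C | starting material
10 | 1-[6,6-dimethoxy-5-(3-methylbut-2-enyl)-4-(trimethylsilyloxy)cyclohexa-1,4-dien-1-yl]ethanone | CC(=O)C1=CCC(O[Si](C)(C)C)=C(CC=C(C)C)C1(OC)OC | intermediate
11 | 1-[2-methoxy-3-(3-methylbut-2-enyl)-4-(trimethylsilyloxy)phenyl]ethanone | CC(=O)c1ccc(O[Si](C)(C)C)c(CC=C(C)C)c1OC | intermediate
12 | 1-[4-hydroxy-2-methoxy-3-(3-methylbut-2-enyl)phenyl]ethanone | CC(=O)c1ccc(O)c(CC=C(C)C)c1OC | intermediate
13 | 1-[2-methoxy-4-(methoxymethoxy)-3-(3-methylbut-2-enyl)phenyl]ethanone | CC(=O)c1ccc(OCOC)c(CC=C(C)C)c1OC | intermediate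
14 | methyl 4-hydroxybenzoate | COC(=O)c1ccc(O)cc1 | starting material
15 | methyl 4-(methoxymethoxy)benzoate | COCOc1ccc(cc1)C(=O)OC | intermediate
16 | 1-[2-methoxy-4-(methoxymethoxy)-3-(3-methylbut-2-enyl)phenyl]-3-[4-(methoxymethoxy)phenyl]propane-1,3-dione | COCOc1ccc(cc1)C(=O)CC(=O)c1ccc(OCOC)c(CC=C(C)C)c1OC | intermediate
17 | 1-[4-hydroxy-2-methoxy-3-(3-methylbut-2-enyl)phenyl]-3-(4-hydroxyphenyl)propane-1,3-dione | COc1c(C(=O)CC(=O)c2ccc(O)cc2)ccc(O)c1CC=C(C)C | target

**Step count**

Total step count: 9. Longest linear sequence: 8 steps (steps 1 to 6, then 8 and 9); step 7 is a one-step side branch.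

**Steps most likely to fail**

Step 5. The cycloaddition of the crowded, fully substituted ketene acetal terminus may be slow. The volatile ynone could then polymerise or be attacked at its ketone carbonyl. If water reaches adduct 10 before methanol is lost, ketal hydrolysis would erase the methyl ether.

The fallback sets out from 8, uses an alkynoate and reverses the polarity of the Claisen condensation. Heating 8 with methyl propiolate, the dienophile on which this diene class is best documented and which has no ketone, should give methyl 6,6-dimethoxy-5-(3-methylbut-2-enyl)-4-(trimethylsilyloxy)cyclohexa-1,4-diene-1-carboxylate F1. Loss of methanol should give methyl 2-methoxy-3-(3-methylbut-2-enyl)-4-(trimethylsilyloxy)benzoate F2, and dilute acid methyl 4-hydroxy-2-methoxy-3-(3-methylbut-2-enyl)benzoate F3. MOMCl and i-Pr2NEt convert this into methyl 2-methoxy-4-(methoxymethoxy)-3-(3-methylbut-2-enyl)benzoate F4. Ring A now enters as the ester: the sodium enolate of 1-[4-(methoxymethoxy)phenyl]ethanone F5 (from 4-hydroxyacetophenone and MOMCl) is acylated by F4 (NaH, THF, reflux). This gives 16, where the route is rejoined.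

Step 3. After C-acylation, chloride may demethylate the dimethoxycarbenium ion faster than the amine deprotonates it, which gives the β-keto ester. The amine may also divert acetyl chloride to ketene.

The fallback sets out from 5 and accepts the demethylation. Compound 5 and acetyl chloride without amine should give methyl 2-acetyl-5-methylhex-4-enoate F6 and chloromethane. F6 is also available from methyl acetoacetate and prenyl bromide, should step 2 be the weak point. Me3SiCl and Et3N give methyl 5-methyl-2-[1-(trimethylsilyloxy)ethylidene]hex-4-enoate F7. LDA and Me3SiCl then give 1-methoxy-2-(3-methylbut-2-enyl)-1,3-bis(trimethylsilyloxy)buta-1,3-diene F8. Thermal Diels–Alder addition of F8 to 9 should give 1-[6-methoxy-5-(3-methylbut-2-enyl)-4,6-bis(trimethylsilyloxy)cyclohexa-1,4-dien-1-yl]ethanone F9. Loss of methanol gives 1-[3-(3-methylbut-2-enyl)-2,4-bis(trimethylsilyloxy)phenyl]ethanone F10, and dilute acid gives 1-[2,4-dihydroxy-3-(3-methylbut-2-enyl)phenyl]ethanone F11. The two hydroxyls are no longer differentiated by the cycloaddition. They are told apart by the hydrogen bond of the 2-OH to the ketone: MOMCl, K2CO3 and acetone should alkylate only the 4-OH to give 1-[2-hydroxy-4-(methoxymethoxy)-3-(3-methylbut-2-enyl)phenyl]ethanone F12. MeI, K2CO3 and DMF then methylate the chelated 2-OH to give 13, where the route is rejoined without step 6.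

Step 9. Acid may protonate the prenyl double bond, and the adjacent phenol may then close to a 2,2-dimethylchroman. Methanol or HCl may also add to the alkene before both MOM groups are gone.

The fallback sets out from 12 and 14 and replaces the acid-labile groups by silyl ethers. Compound 12 with i-Pr3SiCl and imidazole (DMF) gives 1-[2-methoxy-3-(3-methylbut-2-enyl)-4-tri(propan-2-yl)silyloxyphenyl]ethanone F13. Compound 14 gives in the same way methyl 4-tri(propan-2-yl)silyloxybenzoate F14. Claisen condensation with LiN(SiMe3)2 in THF (−78 °C to rt) should give 1-[2-methoxy-3-(3-methylbut-2-enyl)-4-tri(propan-2-yl)silyloxyphenyl]-3-[4-tri(propan-2-yl)silyloxyphenyl]propane-1,3-dione F15. Partial loss of a silyl group to lithium methoxide would not matter here. Bu4NF buffered with AcOH (THF, 0 °C) removes both silyl groups without acid strong enough to touch the prenyl group and gives 17.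

**Further compounds**

F1 | step 5 | methyl 6,6-dimethoxy-5-(3-methylbut-2-enyl)-4-(trimethylsilyloxy)cyclohexa-1,4-diene-1-carboxylate | COC(=O)C1=CCC(O[Si](C)(C)C)=C(CC=C(C)C)C1(OC)OC
F2 | step 5 | methyl 2-methoxy-3-(3-methylbut-2-enyl)-4-(trimethylsilyloxy)benzoate | COC(=O)c1ccc(O[Si](C)(C)C)c(CC=C(C)C)c1OC
F3 | step 5 | methyl 4-hydroxy-2-methoxy-3-(3-methylbut-2-enyl)benzoate | COC(=O)c1ccc(O)c(CC=C(C)C)c1OC
F4 | step 5 | methyl 2-methoxy-4-(methoxymethoxy)-3-(3-methylbut-2-enyl)benzoate | COCOc1ccc(C(=O)OC)c(OC)c1CC=C(C)C
F5 | step 5 | 1-[4-(methoxymethoxy)phenyl]ethanone | CC(=O)c1ccc(OCOC)cc1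
F6 | step 3 | methyl 2-acetyl-5-methylhex-4-enoate | COC(=O)C(CC=C(C)C)C(C)=O
F7 | step 3 | methyl 5-methyl-2-[1-(trimethylsilyloxy)ethylidene]hex-4-enoate | COC(=O)C(CC=C(C)C)=C(C)O[Si](C)(C)C
F8 | step 3 | 1-methoxy-2-(3-methylbut-2-enyl)-1,3-bis(trimethylsilyloxy)buta-1,3-diene | COC(O[Si](C)(C)C)=C(CC=C(C)C)C(=C)O[Si](C)(C)C
F9 | step 3 | 1-[6-methoxy-5-(3-methylbut-2-enyl)-4,6-bis(trimethylsilyloxy)cyclohexa-1,4-dien-1-yl]ethanone | CC(=O)C1=CCC(O[Si](C)(C)C)=C(CC=C(C)C)C1(OC)O[Si](C)(C)C
F10 | step 3 | 1-[3-(3-methylbut-2-enyl)-2,4-bis(trimethylsilyloxy)phenyl]ethanone | CC(=O)c1ccc(O[Si](C)(C)C)c(CC=C(C)C)c1O[Si](C)(C)C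
F11 | step 3 | 1-[2,4-dihydroxy-3-(3-methylbut-2-enyl)phenyl]ethanone | CC(=O)c1ccc(O)c(CC=C(C)C)c1O
F12 | step 3 | 1-[2-hydroxy-4-(methoxymethoxy)-3-(3-methylbut-2-enyl)phenyl]ethanone | CC(=O)c1ccc(OCOC)c(CC=C(C)C)c1O
F13 | step 9 | 1-[2-methoxy-3-(3-methylbut-2-enyl)-4-tri(propan-2-yl)silyloxyphenyl]ethanone | CC(=O)c1ccc(O[Si](C(C)C)(C(C)C)C(C)C)c(CC=C(C)C)c1OC
F14 | step 9 | methyl 4-tri(propan-2-yl)silyloxybenzoate | COC(=O)c1ccc(O[Si](C(C)C)(C(C)C)C(C)C)cc1
F15 | step 9 | 1-[2-methoxy-3-(3-methylbut-2-enyl)-4-tri(propan-2-yl)silyloxyphenyl]-3-[4-tri(propan-2-yl)silyloxyphenyl]propane-1,3-dione | COc1c(C(=O)CC(=O)c2ccc(O[Si](C(C)C)(C(C)C)C(C)C)cc2)ccc(O[Si](C(C)C)(C(C)C)C(C)C)c1CC=C(C)C
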